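Tuesday's run, with more initiator than Wednesday's, reads flat in target at 22.0% of the substrate charged from 2.00 h to 10.0 h, with 67.8% of the substrate still there, so within the scatter Tuesday's readings no longer move after the first one, and they stand well short of using up the substrate.

all flasks: substrate 0.20 M

| flask | partner | transfer agent | initiator | remark | time |
|---|---|---|---|---|---|
| Wednesday's | 0.22 M | 0.20 M | 0.13 mM | run made earlier |  |
| Tuesday's | 0.22 M | 0.20 M | 8.2 mM | run made earlier |  |
| red | 0.220 M | 0.200 M | 0.12 mM |  | 20 h |
| ochre | 0.220 M | 0.200 M | 0.40 mM |  | 20 h |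
| blue | 0.220 M | 0.200 M | 1.2 mM |  | 20 h |
| grey | 0.220 M | 0.200 M | 3.0 mM |  | 20 h |
| green | 0.220 M | 0.200 M | 10 mM |  | 20 h |

| run | time / h | target / % | substrate / % |
|---|---|---|---|
| Wednesday's | 2.00 | 1.0 | 97.0 |
| Wednesday's | 4.00 | 2.4 | 96.2 |
| Wednesday's | 6.00 | 3.3 | 96.0 |
| Wednesday's | 8.00 | 2.6 | 95.2 |
| Wednesday's | 10.0 | 0.5 | 96.2 |
| Tuesday's | 2.00 | 21.7 | 67.9 |
| Tuesday's | 4.00 | 21.6 | 67.5 |
| Tuesday's | 6.00 | 22.7 | 69.0 |
| Tuesday's | 8.00 | 22.5 | 66.8 |
| Tuesday's | 10.0 | 21.4 | 67.9 |

(each reading ± 1 percentage point)

- the numbers in the tables scatter with a standard deviation of 1 percentage point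
- "hardly changes" means that all values lie within two and a half points (for a concentration: within two and a half percent of the largest)

* amount of target at the end, in percent of the substrate charged for red, ochre, blue, grey, green, in this order
* how that number moves from the first to the last of them (hardly changes / falls all the way / rises, then falls / falls, then rises / rises all the way)

The asked time of 20 h is ten times that first reading, so I read each end value as a plateau and the question becomes how the plateau moves with the initiator charge. Two amounts answer that: the substrate lost on Tuesday, 32.2%, and on Wednesday, 3.88%. Their ratio reads 8.29, with Wednesday's small loss carrying most of the scatter, while the charges differ by 63.1 and the root of that is 7.94, so these two runs read, within their scatter, as a loss that goes with the root of the charge. My reckoning assumes that target follows the loss, and I carry the root plateau, Tuesday's plateau scaled by the root of the charge ratio, here to green's charge: 24.3%. Scaled down the same way, the row from red to green is 2.66%, 4.85%, 8.41%, 13.3% and 24.3%.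

The forecast, reading the rise in substrate lost as one that “is a square-root dependence”, gives 2.7%, 5.2%, 9%, 13.7% and 23.5%, and says the row rises all the way; at green it stands below my figure.

The flasks give 2.37%, 4.76%, 8.68%, 13.8% and 23.6%, and the row rises all the way.

    partner + first chain carrier → target + second chain carrier (k = 10900 M⁻¹ s⁻¹)
    2 first chain carrier → ended chains A (k = 1.10 × 10⁶ M⁻¹ s⁻¹)
    substrate + second chain carrier → by-product + first chain carrier (k = 641 M⁻¹ s⁻¹)
    transfer agent + first chain carrier → side product + idle radical (kL = 23.7 M⁻¹ s⁻¹)
    2 idle radical → ended radicals (k = 1.60 × 10⁷ M⁻¹ s⁻¹)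
    substrate + initiating radical → capped initiator + first chain carrier (k = 36000 M⁻¹ s⁻¹)
    partner → decomposed reagent (k = 3.80 × 10⁻⁴ s⁻¹)
    2 second chain carrier → ended chains B (k = 2.00 × 10⁸ M⁻¹ s⁻¹)
    target ⇌ isomer of the product (K = 0.409, k = 1.38 × 10⁻⁴ s⁻¹)
    initiator → 2 initiating radical (k = 2.70 × 10⁻⁴ s⁻¹)

Green ends 0.70 percentage points below the root plateau, and at 20.0 h its partner, the limiting reagent there, stands at 0% of its charge with 64.4% of the substrate left, while a run ten times as long changes nothing in its target. Scaled down to red's charge, the root plateau reads 2.66%, and red holds 2.37%.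

The readings come from a simulation with constants of no real substance; scatter was added.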